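**Plan**
- Retrosynthesis: (a) C3–C4 of ring A is cut by reversing a ring contraction, so the formyl carbon C19 becomes a ring atom between C3 and C4 of a seven-membered 4,19-epoxy 3-silyl ether; (b) C19=C4 by ring-closing metathesis; (c) C11–C12 by alkyl–alkyl Suzuki–Miyaura coupling; (d) C2–C3 by anti γ-borylallylboration; (e) C10–C1 and C10–C20 by enolate alkylations.
- Forward: ring B is (S)-carvone. C10 is quaternized, the seven-membered ring is closed onto the native isopropenyl group, the alkene is epoxidized on the α face, the side chain is coupled, and ring A arises last by 7→6 contraction. Saponification, desilylation and C2 acetylation finish.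
- Enabling feature: ring A carries the β-hydroxy aldehyde array C3(OH)–C4(CH3)(CHO), with C19 exocyclic on the quaternary C4 next to carbinol C3. This is the array a 2,3-epoxy silyl ether gives by a 1,2-shift.
- Stereochemistry: C5 from (S)-carvone; C10 by alkylation anti to isopropenyl; C2/C3 by the isopinocampheyl reagent; C4 by stereospecific anti migration from the α-epoxide (made by double inversion through a bromohydrin); C9 by hydroboration anti to C20; C13 from (R)-monomethyl 3-methylglutarate.

Key step: step 12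

Remark: labdane numbering is used (ring A C1–C5/C10, ring B C5–C10, side chain C11–C16, C17 on C8, C18/C19 on C4, C20 on C10), α means the face of the C10 methyl group C20, and 3 is carried as a C6-epimer mixture because that centre is planarized in step 2.

Step 1
Reactants: 1 (S)-(+)-carvone
Product: 3 trans-6-methylcarvone, via lithium dienolate 2 (not isolated)
Conditions: LiN(i-Pr)2 (LDA), THF, −78 °C; MeI, −78 → 0 °C
Reagents that add atoms: iodomethane, CI
Why: Kinetic α′-deprotonation and enolate alkylation should give the 6-methyl ketone mainly as the trans epimer; the new centre is erased in step 2.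

Step 2
Reactants: 3 trans-6-methylcarvone
Product: 5 keto ester with the CH2CO2Et arm trans to isopropenyl, via lithium dienolate 4 (not isolated)
Conditions: LDA, THF, −78 °C; BrCH2CO2Et, DMPU, −78 → 0 °C
Reagents that add atoms: ethyl bromoacetate, CCOC(=O)CBr
Why: Enolate alkylation with a reactive α-halo ester should occur anti to the neighbouring isopropenyl group, setting quaternary C10 with C20 cis and C1 trans to the C5 substituent.

Step 3
Reactants: 5 keto ester
Product: 6 allylic alcohol/primary alcohol diol (both C9 epimers)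
Conditions: LiAlH4, Et2O, 0 °C
Reagents that add atoms: none
Why: Hydride reduction takes the ester to the primary alcohol and reduces the hindered enone 1,2; the carbinol configuration is irrelevant because step 4 reoxidizes it.

Step 4
Reactants: 6 diol
Product: 7 keto aldehyde (C10–CH2–CHO, enone restored)
Conditions: Dess–Martin periodinane, NaHCO3, CH2Cl2, rt
Reagents that add atoms: none
Why: Dess–Martin oxidation converts both alcohols in one operation under buffered, non-epimerizing conditions.

Step 5
Reactants: 7 keto aldehyde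
Product: 9 (2S,3R)-ene-diol, via borinate adduct 8 (not isolated)
Conditions: (+)-Ipc2BH, 2-(propa-1,2-dien-1-yl)-1,3,2-dioxaborinane, Et2O, 0 °C; add 7, −78 °C; then H2O2, aq NaHCO3, THF, 0 °C
Reagents that add atoms: [(E)-3-(1,3,2-dioxaborinan-2-yl)allyl]bis(isopinocampheyl)borane, C(/C=C/B1OCCCO1)B([C@H]2C[C@H]3C[C@@H]([C@@H]2C)C3(C)C)[C@H]4C[C@H]5C[C@@H]([C@@H]4C)C5(C)C; hydrogen peroxide, OO
Why: Anti-selective γ-borylallylboration through a Zimmerman–Traxler chair (E-reagent gives anti; the isopinocampheyl groups from (−)-α-pinene direct attack to the Re face of the aldehyde), followed by C–B oxidation with retention, should set C2 (S) and C3 (R); the hindered enone should not compete.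

Step 6
Reactants: 9 ene-diol
Product: 10 seven-membered-ring enone diol (C19=C4 alkene, 2β,3β-diol)
Conditions: second-generation Grubbs catalyst, toluene (high dilution), 80 °C
Reagents that add atoms: none
Why: Ring-closing metathesis of the allylic-alcohol vinyl group with the isopropenyl group should close the trans-fused cycloheptene from the two trans-diequatorial arms; the electron-poor trisubstituted enone alkene is inert.

Step 7
Reactants: 10 enone diol
Product: 11 2,3-bis(tert-butyldimethylsilyl) ether
Conditions: TBSOTf, 2,6-lutidine, CH2Cl2, −78 → 0 °C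
Reagents that add atoms: tert-butyldimethylsilyl triflate, CC(C)(C)[Si](C)(C)OS(=O)(=O)C(F)(F)F
Why: Silylation installs the silyl ether needed on C3 for the rearrangement and blocks hydroxyl-directed delivery to the β face.

Step 8
Reactants: 11 bis-silyl ether
Product: 13 4α,19α-epoxide, via bromohydrin 12 (not isolated)
Conditions: NBS, DME/H2O, 0 °C; then K2CO3, MeOH, rt
Reagents that add atoms: water, O
Why: Halohydrin formation and epoxide closure by double inversion (bromonium on the open β face, Markovnikov trans-diaxial opening by water at C4 from the α face, then SN2 closure onto C19) should place the oxygen on the α face, syn to C20 and trans to the C3 silyl ether, which is the face direct peracid attack would avoid; the enone alkene does not react.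

Step 9
Reactants: 13 epoxy enone
Product: 14 exocyclic diene (C9=C11H2 conjugated with C7=C8)
Conditions: Ph3PCH3Br, KOt-Bu, toluene, 80 °C
Reagents that add atoms: methyltriphenylphosphonium bromide, C[P+](c1ccccc1)(c1ccccc1)c1ccccc1.[Br-]
Why: Wittig methylenation of the only carbonyl group supplies C11; the non-nucleophilic ylide should leave the trisubstituted epoxide and silyl ethers untouched.

Step 10
Reactants: 15 (R)-monomethyl 3-methylglutarate
Product: 16 methyl (3S)-4-bromo-3-methylbutanoate
Conditions: HgO, Br2, CCl4, reflux, dark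
Reagents that add atoms: bromine, BrBr
Why: Hunsdiecker bromodecarboxylation (Cristol–Firth variant) replaces CO2H by Br without touching the stereocentre; the descriptor changes from R to S only through the priority switch.

Step 11
Reactants: 14 exocyclic diene; 16 methyl (3S)-4-bromo-3-methylbutanoate
Product: 18 coupled methyl ester, via B-alkyl-9-BBN 17 (not isolated)
Conditions: 9-BBN, THF, 0 °C → rt; then 16, Pd(OAc)2, PCy3, K3PO4·H2O, THF, rt
Reagents that add atoms: none
Why: Hydroboration of the terminal methylene from the β face, anti to the axial C20 on the adjacent C10, delivers H to C9 (9β-H, side chain α), and the primary alkylborane then undergoes alkyl–alkyl Suzuki–Miyaura coupling with the primary bromide, forming C11–C12 with C13 already in place.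

Step 12
Reactants: 18 coupled epoxy silyl ether
Product: 19 ring-contracted 19-aldehyde (2β,3β-bis-silyloxy, methyl ester)
Conditions: MeAl(OC6H2-4-Br-2,6-t-Bu2)2 (2 equiv), CH2Cl2, −78 → −20 °C
Reagents that add atoms: none
Why: The aluminium phenoxide binds the epoxide oxygen, the tertiary C4–O bond ionizes, and the C19–C3 σ bond, held anti to it in the seven-membered ring, shifts from C19 to C4 in a concerted 1,2-migration while C19 collapses to the aldehyde. The closest known reaction type is the organoaluminium-promoted rearrangement of 2,3-epoxy silyl ethers to β-siloxy aldehydes (a Meinwald/semipinacol rearrangement), run here as the ring contraction known for 1-methylcycloalkene oxides and cyclic epoxy alcohol derivatives. Ring A closes by this 1,2-shift: the carbocycle C1–C2–C3–C19–C4–C5–C10 contracts to the six-membered ring and C19 is extruded as the exocyclic formyl group. C4 is set by inversion, because C3 enters anti to the departing α-oxygen, which places CHO α (axial, syn to C20) and C18 β; C3 migrates with retention and keeps its β-silyloxy group. The step needs C3 migration to outrun hydride shift from C19 (ring-retained ketone) and proton loss from C18 (allylic alcohol); the bulky oxophilic Lewis acid, the migratory preference of the siloxy-bearing carbon and the anti alignment of the ring bond should secure this, and the remote ester and C7=C8 alkene are spectators.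

Step 13
Reactants: 19 aldehyde methyl ester
Product: 20 15-carboxylic acid (bis-silyl ether)
Conditions: LiOH, THF/H2O, rt; dilute HCl work-up
Reagents that add atoms: lithium hydroxide, [Li+].[OH-]
Why: Saponification is done while both hydroxyls are silylated, so the non-enolizable β-siloxy aldehyde can neither dehydrate nor undergo retro-aldol cleavage.

Step 14
Reactants: 20 bis-silyl acid
Product: 21 2β,3β-dihydroxy-19-oxo acid
Conditions: HF·pyridine, pyridine, THF, 0 °C → rt
Reagents that add atoms: none
Why: Acidic fluoride desilylation frees both hydroxyls without the basic conditions that would risk retro-aldol cleavage of the β-hydroxy aldehyde.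

Step 15
Reactants: 21 dihydroxy acid
Product: 22 target CNP0180877.1
Conditions: Ac2O, pyridine, CH2Cl2, 0 °C; aqueous work-up
Reagents that add atoms: acetic anhydride, CC(=O)OC(C)=O
Why: Selective acylation should take the equatorial C2 hydroxyl in preference to the axial C3 hydroxyl flanked by quaternary C4; any mixed anhydride at C15 is hydrolysed on work-up.

**Compound list**
1 | (S)-(+)-carvone, (5S)-2-methyl-5-(prop-1-en-2-yl)cyclohex-2-en-1-one | CC1=CC[C@@H](CC1=O)C(C)=C | starting material
2 | lithium cross-conjugated dienolate of 1 | [Li]OC1=C[C@H](CC=C1C)C(C)=C | intermediate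
3 | (5S,6R)-2,6-dimethyl-5-(prop-1-en-2-yl)cyclohex-2-en-1-one (trans-6-methylcarvone, major epimer) | C[C@H]1C(=O)C(C)=CC[C@@H]1C(C)=C | intermediate
4 | lithium dienolate of 3 | [Li]OC1=C(C)[C@H](CC=C1C)C(C)=C | intermediate
5 | ethyl 2-[(1R,6R)-1,3-dimethyl-2-oxo-6-(prop-1-en-2-yl)cyclohex-3-en-1-yl]acetate | CCOC(=O)C[C@@]1(C)C(=O)C(C)=CC[C@@H]1C(C)=C | intermediate
6 | 2-[(1R,6R)-2-hydroxy-1,3-dimethyl-6-(prop-1-en-2-yl)cyclohex-3-en-1-yl]ethanol (both carbinol epimers) | OCC[C@@]1(C)C(O)C(C)=CC[C@@H]1C(C)=C | intermediate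
7 | 2-[(1R,6R)-1,3-dimethyl-2-oxo-6-(prop-1-en-2-yl)cyclohex-3-en-1-yl]acetaldehyde | O=CC[C@@]1(C)C(=O)C(C)=CC[C@@H]1C(C)=C | intermediate
8 | allylboration adduct: C2–O–B(isopinocampheyl)2 borinate with the 1,3,2-dioxaborinan-2-yl group on C3 | C=C[C@@H](B1OCCCO1)[C@H](C[C@@]2(C)C(=O)C(C)=CC[C@@H]2C(C)=C)OB([C@H]3C[C@H]4C[C@@H]([C@@H]3C)C4(C)C)[C@H]5C[C@H]6C[C@@H]([C@@H]5C)C6(C)C | intermediate
9 | (5R,6R)-6-[(2S,3R)-2,3-dihydroxypent-4-en-1-yl]-2,6-dimethyl-5-(prop-1-en-2-yl)cyclohex-2-en-1-one | O[C@@H](C[C@@]1(C)C(=O)C(C)=CC[C@@H]1C(C)=C)[C@H](O)C=C | intermediate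
10 | trans-fused 6–7 enone diol: seven-membered ring C1–C2–C3–C19=C4–C5–C10, 2β,3β-diol, 9-oxo-Δ7 | O[C@H]1C[C@@]2(C)C(=O)C(C)=CC[C@@H]2C(C)=C[C@H]1O | intermediate
11 | 2β,3β-bis(tert-butyldimethylsilyl) ether of 10 | CC(C)(C)[Si](C)(C)O[C@H]1C[C@@]2(C)C(=O)C(C)=CC[C@@H]2C(C)=C[C@H]1O[Si](C)(C)C(C)(C)C | intermediate
12 | bromohydrin of 11: 19β-bromo-4α-hydroxy | CC(C)(C)[Si](C)(C)O[C@H]1C[C@@]2(C)C(=O)C(C)=CC[C@@H]2[C@](C)(O)[C@@H](Br)[C@H]1O[Si](C)(C)C(C)(C)C | intermediate
13 | 4α,19α-epoxide (oxygen syn to C20, trans to the C3 silyl ether), 9-oxo-Δ7 | CC(C)(C)[Si](C)(C)O[C@H]1C[C@@]2(C)C(=O)C(C)=CC[C@@H]2[C@]3(C)O[C@@H]3[C@H]1O[Si](C)(C)C(C)(C)C | intermediate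
14 | 9(11)-methylene diene of 13 | CC(C)(C)[Si](C)(C)O[C@H]1C[C@@]2(C)C(=C)C(C)=CC[C@@H]2[C@]3(C)O[C@@H]3[C@H]1O[Si](C)(C)C(C)(C)C | intermediate
15 | (3R)-5-methoxy-3-methyl-5-oxopentanoic acid, (R)-monomethyl 3-methylglutarate | OC(=O)C[C@@H](C)CC(=O)OC | starting material
16 | methyl (3S)-4-bromo-3-methylbutanoate | BrC[C@@H](C)CC(=O)OC | intermediate
17 | B-alkyl-9-BBN at C11 (9β-H), epoxide and silyl ethers as in 14 | CC(C)(C)[Si](C)(C)O[C@H]1C[C@@]2(C)[C@H](CB3C4CCCC3CCC4)C(C)=CC[C@@H]2[C@]5(C)O[C@@H]5[C@H]1O[Si](C)(C)C(C)(C)C | intermediate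
18 | methyl ester with the full (13R) side chain on C9, 4α,19α-epoxide, 2β,3β-bis-silyl ether, Δ7 | CC(C)(C)[Si](C)(C)O[C@H]1C[C@@]2(C)[C@H](CC[C@@H](C)CC(=O)OC)C(C)=CC[C@@H]2[C@]3(C)O[C@@H]3[C@H]1O[Si](C)(C)C(C)(C)C | intermediate
19 | methyl 2β,3β-bis(tert-butyldimethylsilyloxy)-19-oxolabd-7-en-15-oate (C19 formyl α, C18 methyl β, 13R) | CC(C)(C)[Si](C)(C)O[C@H]1C[C@@]2(C)[C@H](CC[C@@H](C)CC(=O)OC)C(C)=CC[C@@H]2[C@](C)(C=O)[C@H]1O[Si](C)(C)C(C)(C)C | intermediate
20 | 15-carboxylic acid of 19 | CC(C)(C)[Si](C)(C)O[C@H]1C[C@@]2(C)[C@H](CC[C@@H](C)CC(=O)O)C(C)=CC[C@@H]2[C@](C)(C=O)[C@H]1O[Si](C)(C)C(C)(C)C | intermediate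
21 | 2β,3β-dihydroxy-19-oxolabd-7-en-15-oic acid | O[C@H]1C[C@@]2(C)[C@H](CC[C@@H](C)CC(=O)O)C(C)=CC[C@@H]2[C@](C)(C=O)[C@H]1O | intermediate
22 | CNP0180877.1, 2β-acetoxy-3β-hydroxy-19-oxolabd-7-en-15-oic acid | CC(=O)O[C@H]1C[C@@]2(C)[C@H](CC[C@@H](C)CC(=O)O)C(C)=CC[C@@H]2[C@](C)(C=O)[C@H]1O | target

Total step count: 15. Longest linear sequence: 14 steps (steps 1–9 and 11–15 from (S)-carvone).

**Steps most likely to fail**

1. Step 12 (key step). The process at risk is the migration itself: hydride shift from C19 or proton loss from C18 may outrun the shift of C3, or the bulky Lewis acid may fail to engage the epoxide oxygen lying under C20. The fallback sets out from 11 and returns at 19. Direct epoxidation of 11 with mCPBA on the open β face should give the β-epoxide F1. Methylenation as in step 9 gives diene F2, hydroboration with 9-BBN gives the alkylborane F3, and coupling with 16 as in step 11 gives ester F4. MgBr2·OEt2 then opens the epoxide at tertiary C4 with inversion to the trans-bromohydrin F5 (4α-bromo, 19β-hydroxy). Treatment of F5 with AgBF4 in CH2Cl2 at low temperature ionizes the tertiary bromide and the ring carbon C3 anti to it migrates. This is the classical ring contraction of trans-2-halocycloalkanols (halohydrin semipinacol rearrangement) and should deliver 19 with the same C4 configuration.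

2. Step 8. The process at risk is facial selectivity: if the bromonium ion forms on the α face, the double inversion would lead to the β-epoxide. The fallback sets out from 11 and returns at 13. In that case direct oxygen transfer with mCPBA (NaHCO3, CH2Cl2, 0 °C) would attack the same preferred α face and give 13 in a single syn epoxidation. No new compound is made.

3. Step 11. The process at risk is the cross-coupling: slow oxidative addition of the β-branched primary bromide may let β-hydride elimination and protodeboronation win. The fallback sets out from 14 (through 17) and returns at 18. Borane 17 is oxidized with NaBO3·4H2O to the primary alcohol F6, which Dess–Martin periodinane converts to the aldehyde F7 (used at once, cold). Bromide 16 and PPh3 give the phosphonium bromide F8, and NaN(SiMe3)2 turns it into the ylide F9. Wittig reaction of F9 with F7 gives the Z-alkene F10, and diimide (TsNHNH2, NaOAc) reduces the disubstituted alkene in preference to C7=C8 to give 18.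

Further compounds
F1 | step 12 | 4β,19β-epoxide diastereomer of 13 (9-oxo-Δ7) | CC(C)(C)[Si](C)(C)O[C@H]1C[C@@]2(C)C(=O)C(C)=CC[C@@H]2[C@@]3(C)O[C@H]3[C@H]1O[Si](C)(C)C(C)(C)C
F2 | step 12 | 9(11)-methylene diene of F1 | CC(C)(C)[Si](C)(C)O[C@H]1C[C@@]2(C)C(=C)C(C)=CC[C@@H]2[C@@]3(C)O[C@H]3[C@H]1O[Si](C)(C)C(C)(C)C
F3 | step 12 | B-alkyl-9-BBN of F2 (C11–B, 9β-H) | CC(C)(C)[Si](C)(C)O[C@H]1C[C@@]2(C)[C@H](CB3C4CCCC3CCC4)C(C)=CC[C@@H]2[C@@]5(C)O[C@H]5[C@H]1O[Si](C)(C)C(C)(C)C
F4 | step 12 | coupled methyl ester with 4β,19β-epoxide | CC(C)(C)[Si](C)(C)O[C@H]1C[C@@]2(C)[C@H](CC[C@@H](C)CC(=O)OC)C(C)=CC[C@@H]2[C@@]3(C)O[C@H]3[C@H]1O[Si](C)(C)C(C)(C)C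
F5 | step 12 | trans-bromohydrin: 4α-bromo-19β-hydroxy methyl ester | CC(C)(C)[Si](C)(C)O[C@H]1C[C@@]2(C)[C@H](CC[C@@H](C)CC(=O)OC)C(C)=CC[C@@H]2[C@](C)(Br)[C@@H](O)[C@H]1O[Si](C)(C)C(C)(C)C
F0 | step 8 | none | none
F6 | step 11 | C11 primary alcohol (9β-H) with 4α,19α-epoxide | CC(C)(C)[Si](C)(C)O[C@H]1C[C@@]2(C)[C@H](CO)C(C)=CC[C@@H]2[C@]3(C)O[C@@H]3[C@H]1O[Si](C)(C)C(C)(C)C
F7 | step 11 | C11 aldehyde | CC(C)(C)[Si](C)(C)O[C@H]1C[C@@]2(C)[C@H](C=O)C(C)=CC[C@@H]2[C@]3(C)O[C@@H]3[C@H]1O[Si](C)(C)C(C)(C)C
F8 | step 11 | [(2S)-4-methoxy-2-methyl-4-oxobutyl]triphenylphosphonium bromide | COC(=O)C[C@H](C)C[P+](c1ccccc1)(c1ccccc1)c1ccccc1.[Br-]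
F9 | step 11 | ylide of F8 | COC(=O)C[C@H](C)C=P(c1ccccc1)(c1ccccc1)c1ccccc1
F10 | step 11 | (11Z)-alkene: 18 with a C11=C12 double bond | CC(C)(C)[Si](C)(C)O[C@H]1C[C@@]2(C)[C@H](/C=C\[C@@H](C)CC(=O)OC)C(C)=CC[C@@H]2[C@]3(C)O[C@@H]3[C@H]1O[Si](C)(C)C(C)(C)C
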